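The vessel was closed, stirred and isothermal. It held starting material (A), partner and second substrate. Partner binds A reversibly to give target (T) and binds second substrate reversibly to give second product, while second substrate also condenses with itself.

the same everywhere: starting material 0.10 M
- winter: partner 0.11 M; second substrate 0.10 M; run made earlier
- dawn: partner 0.33 M; second substrate 0.10 M; run made earlier
- south-west: partner 0.0950 M; second substrate 0.100 M; time 4.0 d
- south: partner 0.210 M; second substrate 0.100 M; time 4.0 d
- south-east: partner 0.140 M; second substrate 0.100 M; time 4.0 d

| run | time / h | target / % | starting material / % |
|---|---|---|---|
| winter | 10.0 | 20.4 | 78.6 |
| winter | 20.0 | 31.3 | 68.7 |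
| winter | 30.0 | 35.1 | 63.5 |
| winter | 40.0 | 39.8 | 60.8 |
| winter | 50.0 | 39.8 | 59.3 |
| dawn | 4.00 | 29.4 | 71.6 |
| dawn | 12.0 | 57.1 | 42.4 |
| dawn | 20.0 | 68.1 | 28.3 |
| dawn | 30.0 | 77.9 | 21.5 |
| dawn | 50.0 | 85.0 | 16.5 |

(each reading ± 1 percentage point)

- which of these there is most of at the end, counted by the starting material in it, south-west (starting material / target)
- which of these there is most of at the end, counted by the starting material in it, south (starting material / target)
- which of these there is most of at the end, counted by the starting material in it, south-east (starting material / target)
- final amount of the leader among these, as a percentage of the starting material charged, in south-west
- final amount of the leader among these, as a percentage of the starting material charged, in south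
- final amount of the leader among these, as a percentage of the starting material charged, in south-east

For a reversible binding step, the flask tends to T/A = b/K_d, where b is the free partner and K_d is the dissociation constant of target. The readings give T/A, but b must be inferred. Dawn offered a way in: its partner charge of 0.33 M exceeded the other two charges together, so I counted the whole second substrate as bound to partner, one to one. Its last reading had target at 85.0% and starting material at 16.5%, which left b = 0.145 M. This gave K_d = 0.0281 M, the free partner at which target and starting material stand equal. It remains a reading, resting on that assumption and on taking dawn's last reading as balance.

Winter's target read 39.8% at both 40.0 h and 50.0 h, but each reading scatters by 1 percentage point and its starting material read 60.8% and then 59.3%, so that pair showed no end. The asked 4.0 d is twice that last time, and I reckoned winter and the new flasks as if at balance, which was my assumption and not something the readings showed. On that assumption, K_d turned winter's last T/A into b = 0.0189 M. The partner missing from the balance, 0.0513 M, I placed on second substrate, about half of its charge. Neglecting self-condensation, this gave a second dissociation constant, K_s = 0.0179 M.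

A tie, b = K_d, needs K_d free, 0.0500 M in target and 0.0611 M on second substrate, a bill of 0.139 M. South-west's charge falls short of it, so I called starting material there. South's charge exceeds it, so I called target. South-east's 0.140 M stands level with it, so I called that flask a near tie.

The forecast gave starting material at 63% in south-west, target at 71% in south and target at 53% in south-east, which it called “essentially a tie”.

    starting material + partner ⇌ target (K = 37.6 M⁻¹, k = 0.303 M⁻¹ h⁻¹)
    2 second substrate → self-condensation product (k = 0.0768 M⁻¹ h⁻¹)
    second substrate + partner ⇌ second product (K = 26.9 M⁻¹, k = 0.450 M⁻¹ h⁻¹)

South-west ended with starting material leading at 57.6%, south with target at 73.4%, and south-east with target at 57.3%. South-east kept 29.8% of its partner free, or 0.0417 M, which is more than K_d, and b/(b + K_d) turns that into 59.7% target. A neighbour of south, charged with 0.040 M of second substrate, kept 49% of its partner free, or 0.104 M. The same K_d turns that into 78.7%, and that flask held 78.8% target.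

The data come from a simulation with made-up constants, and the scatter is random.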